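**Retrosynthetic overview**
- The pyranone (ring C) is the only ring built and is closed late, by enol-lactonisation of a 2-(2-oxopropyl)benzoate; both benzene rings (ring A of the isocoumarin, ring B of the benzyl group) are bought in.
- Key C–C bond (C3–C4 of the isocoumarin): intermolecular crossed Claisen-type condensation of the lithium dienolate of an o-toluate ester with N-methoxy-N-methylacetamide.
- Diarylmethane bridge: an aryl Grignard from iodinated ring A adds to the ring B benzaldehyde, followed by ionic deoxygenation of the carbinol.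
- Ring A comes from methyl orsellinate (4-O-benzylation, 2-O-methylation, iodination); ring B from 3,5-bis(benzyloxy)benzyl alcohol (O-methylation, Vilsmeier formylation, chelation-controlled ortho-debenzylation, O-methylation).
- The two phenols are carried as benzyl ethers and released in the last step.

Assumption: the target has no stereocentre and is achiral, so it is made as drawn and no absolute configuration has to be set. The stereocentres in 12 and 17 are racemic and are erased on the way.

**Step 1**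
Reactants: 1 methyl 2,4-dihydroxy-6-methylbenzoate (methyl orsellinate)
Product: 2 methyl 4-(benzyloxy)-2-hydroxy-6-methylbenzoate
Conditions: BnBr (1.05 equiv), K2CO3 (1.2 equiv), acetone, reflux, 8 h
Reagents that add atoms: benzyl bromide, BrCc1ccccc1
Why: Williamson etherification (SN2) is selective for the 4-OH because the 2-OH is hydrogen-bonded to the ester carbonyl and is much less nucleophilic.

**Step 2**
Reactants: 2 methyl 4-(benzyloxy)-2-hydroxy-6-methylbenzoate
Product: 3 methyl 4-(benzyloxy)-2-methoxy-6-methylbenzoate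
Conditions: MeI (3 equiv), K2CO3 (3 equiv), DMF, 50 °C, 12 h
Reagents that add atoms: iodomethane, CI
Why: Williamson O-methylation under more forcing conditions alkylates the remaining chelated phenol and fixes the methoxy group that becomes 8-OMe of the isocoumarin.

**Step 3**
Reactants: 3 methyl 4-(benzyloxy)-2-methoxy-6-methylbenzoate
Product: 4 methyl 4-(benzyloxy)-3-iodo-6-methoxy-2-methylbenzoate
Conditions: NIS (1.05 equiv), TFA (0.3 equiv), MeCN, 0 °C to rt, dark
Reagents that add atoms: N-iodosuccinimide, O=C1CCC(=O)N1I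
Why: Electrophilic aromatic iodination goes to the carbon para to OMe and ortho to OBn next to the methyl group, as 3,5-dialkoxytoluenes are halogenated there and not at the crowded position between the two oxygens.

**Step 4**
Reactants: 5 [3,5-bis(benzyloxy)phenyl]methanol (3,5-bis(benzyloxy)benzyl alcohol)
Product: 6 1,3-bis(benzyloxy)-5-(methoxymethyl)benzene
Conditions: NaH (1.3 equiv), MeI (1.5 equiv), THF, 0 °C to rt
Reagents that add atoms: iodomethane, CI
Why: Williamson methylation of the sodium alkoxide installs the benzylic methyl ether early, where nothing else in the molecule competes.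

**Step 5**
Reactants: 6 1,3-bis(benzyloxy)-5-(methoxymethyl)benzene
Product: 8 2,4-bis(benzyloxy)-6-(methoxymethyl)benzaldehyde, via aryl iminium chloride 7 (not isolated)
Conditions: POCl3 (1.5 equiv), DMF, 0 °C to 70 °C, 3 h; then aq NaOAc, 50 °C
Reagents that add atoms: N,N-dimethylformamide, CN(C)C=O; water, O
Why: Vilsmeier–Haack formylation attacks the position ortho to one benzyloxy and para to the other (next to the CH2OMe arm) rather than the hindered carbon between the two benzyloxy groups, and the iminium salt is hydrolysed on work-up.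

**Step 6**
Reactants: 8 2,4-bis(benzyloxy)-6-(methoxymethyl)benzaldehyde
Product: 9 4-(benzyloxy)-2-hydroxy-6-(methoxymethyl)benzaldehyde
Conditions: MgBr2·OEt2 (3 equiv), toluene/Et2O 5:1, 80 °C, 16 h; then 1 M HCl
Reagents that add atoms: none
Why: Chelation-controlled ether cleavage, in which MgBr2 binds the aldehyde oxygen and the ortho ether oxygen in a six-membered chelate so that bromide removes only the ortho benzyl group by SN2 while the para benzyl ether and the methyl ether stay.

**Step 7**
Reactants: 9 4-(benzyloxy)-2-hydroxy-6-(methoxymethyl)benzaldehyde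
Product: 10 4-(benzyloxy)-2-methoxy-6-(methoxymethyl)benzaldehyde
Conditions: MeI (2 equiv), K2CO3 (2 equiv), DMF, 40 °C
Reagents that add atoms: iodomethane, CI
Why: Williamson O-methylation of the freed ortho phenol gives the methoxy/benzyloxy pattern of ring B without any regiochemical ambiguity.

**Step 8**
Reactants: 4 methyl 4-(benzyloxy)-3-iodo-6-methoxy-2-methylbenzoate; 10 4-(benzyloxy)-2-methoxy-6-(methoxymethyl)benzaldehyde
Product: 12 methyl 4-(benzyloxy)-3-{[4-(benzyloxy)-2-methoxy-6-(methoxymethyl)phenyl](hydroxy)methyl}-6-methoxy-2-methylbenzoate (racemic), via arylmagnesium chloride 11 (not isolated)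
Conditions: 4 (1.1 equiv), i-PrMgCl·LiCl (1.15 equiv), THF, 0 °C to rt, 2 h; then 10, 0 °C to rt, 3 h; aq NH4Cl
Reagents that add atoms: none
Why: Iodine–magnesium exchange with i-PrMgCl·LiCl (Knochel exchange) tolerates the doubly ortho-blocked methyl ester, and the aryl Grignard adds 1,2 to the non-enolisable aldehyde; the carbinol stereocentre forms racemic and is removed in step 9.

**Step 9**
Reactants: 12 methyl 4-(benzyloxy)-3-{[4-(benzyloxy)-2-methoxy-6-(methoxymethyl)phenyl](hydroxy)methyl}-6-methoxy-2-methylbenzoate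
Product: 14 methyl 4-(benzyloxy)-3-{[4-(benzyloxy)-2-methoxy-6-(methoxymethyl)phenyl]methyl}-6-methoxy-2-methylbenzoate, via diarylmethylium trifluoroacetate 13 (not isolated)
Conditions: Et3SiH (3 equiv), TFA (5 equiv), CH2Cl2, −20 °C to 0 °C, 30 min; aq NaHCO3
Reagents that add atoms: none
Why: Ionic hydrogenation, in which TFA ionises the doubly benzylic alcohol to a cation stabilised by ortho/para alkoxy groups on both rings and Et3SiH reduces it by hydride transfer, erasing the carbinol stereocentre.

**Step 10**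
Reactants: 14 methyl 4-(benzyloxy)-3-{[4-(benzyloxy)-2-methoxy-6-(methoxymethyl)phenyl]methyl}-6-methoxy-2-methylbenzoate; 15 N-methoxy-N-methylacetamide
Product: 18 methyl 4-(benzyloxy)-3-{[4-(benzyloxy)-2-methoxy-6-(methoxymethyl)phenyl]methyl}-6-methoxy-2-(2-oxopropyl)benzoate, via lithiated toluate 16 (not isolated), via tetrahedral lithium adduct 17 (not isolated)
Conditions: LiN(i-Pr)2 (1.5 equiv), THF, −78 °C, 30 min; then 15 (2 equiv), −78 °C to −40 °C, 1 h; aq NH4Cl
Reagents that add atoms: none
Why: The ester-conjugated ortho-methyl group is the most acidic site, and its lithium dienolate (a vinylogous ester enolate) is C-acylated by the Weinreb amide in an intermolecular crossed Claisen-type condensation; the chelated tetrahedral adduct prevents over-addition, and no stereocentre remains in the product.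

**Step 11**
Reactants: 18 methyl 4-(benzyloxy)-3-{[4-(benzyloxy)-2-methoxy-6-(methoxymethyl)phenyl]methyl}-6-methoxy-2-(2-oxopropyl)benzoate
Product: 19 6-(benzyloxy)-5-{[4-(benzyloxy)-2-methoxy-6-(methoxymethyl)phenyl]methyl}-8-methoxy-3-methyl-1H-isochromen-1-one
Conditions: p-TsOH·H2O (0.2 equiv), toluene, 4 Å molecular sieves, 100 °C, 3 h
Reagents that add atoms: none
Why: Acid-catalysed enol-lactonisation (intramolecular transesterification), in which the enol of the benzylic ketone attacks the neighbouring ester and loss of methanol gives the conjugated isocoumarin ring C.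

**Step 12**
Reactants: 19 6-(benzyloxy)-5-{[4-(benzyloxy)-2-methoxy-6-(methoxymethyl)phenyl]methyl}-8-methoxy-3-methyl-1H-isochromen-1-one
Product: 20 6-hydroxy-5-{[4-hydroxy-2-methoxy-6-(methoxymethyl)phenyl]methyl}-8-methoxy-3-methyl-1H-isochromen-1-one
Conditions: H2 (1 atm), Pd/C (10 wt% Pd), EtOAc, rt, stopped at full conversion (about 1–2 h)
Reagents that add atoms: none
Why: Catalytic hydrogenolysis cleaves the two aryl benzyl ethers much faster than it touches the unactivated benzylic methyl ether or the conjugated lactone C3=C4 bond, so stopping at full debenzylation gives the target.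

**Compound list**
1 | methyl 2,4-dihydroxy-6-methylbenzoate (methyl orsellinate) | COC(=O)c1c(C)cc(O)cc1O | starting material
2 | methyl 4-(benzyloxy)-2-hydroxy-6-methylbenzoate | COC(=O)c1c(C)cc(OCc2ccccc2)cc1O | intermediate
3 | methyl 4-(benzyloxy)-2-methoxy-6-methylbenzoate | COC(=O)c1c(C)cc(OCc2ccccc2)cc1OC | intermediate
4 | methyl 4-(benzyloxy)-3-iodo-6-methoxy-2-methylbenzoate | COC(=O)c1c(C)c(I)c(OCc2ccccc2)cc1OC | intermediate
5 | [3,5-bis(benzyloxy)phenyl]methanol | OCc1cc(OCc2ccccc2)cc(OCc2ccccc2)c1 | starting material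
6 | 1,3-bis(benzyloxy)-5-(methoxymethyl)benzene | COCc1cc(OCc2ccccc2)cc(OCc2ccccc2)c1 | intermediate
7 | N-{[2,4-bis(benzyloxy)-6-(methoxymethyl)phenyl]methylidene}-N-methylmethanaminium chloride | COCc1cc(OCc2ccccc2)cc(OCc2ccccc2)c1C=[N+](C)C.[Cl-] | intermediate (not isolated)
8 | 2,4-bis(benzyloxy)-6-(methoxymethyl)benzaldehyde | COCc1cc(OCc2ccccc2)cc(OCc2ccccc2)c1C=O | intermediate
9 | 4-(benzyloxy)-2-hydroxy-6-(methoxymethyl)benzaldehyde | COCc1cc(OCc2ccccc2)cc(O)c1C=O | intermediate
10 | 4-(benzyloxy)-2-methoxy-6-(methoxymethyl)benzaldehyde | COCc1cc(OCc2ccccc2)cc(OC)c1C=O | intermediate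
11 | [6-(benzyloxy)-4-methoxy-3-(methoxycarbonyl)-2-methylphenyl]magnesium chloride (LiCl complex) | COC(=O)c1c(C)c([Mg]Cl)c(OCc2ccccc2)cc1OC | intermediate (not isolated)
12 | methyl 4-(benzyloxy)-3-{[4-(benzyloxy)-2-methoxy-6-(methoxymethyl)phenyl](hydroxy)methyl}-6-methoxy-2-methylbenzoate (racemic) | COC(=O)c1c(C)c(C(O)c2c(COC)cc(OCc3ccccc3)cc2OC)c(OCc2ccccc2)cc1OC | intermediate
13 | [6-(benzyloxy)-4-methoxy-3-(methoxycarbonyl)-2-methylphenyl][4-(benzyloxy)-2-methoxy-6-(methoxymethyl)phenyl]methylium trifluoroacetate | COC(=O)c1c(C)c([CH+]c2c(COC)cc(OCc3ccccc3)cc2OC)c(OCc2ccccc2)cc1OC.[O-]C(=O)C(F)(F)F | intermediate (not isolated)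
14 | methyl 4-(benzyloxy)-3-{[4-(benzyloxy)-2-methoxy-6-(methoxymethyl)phenyl]methyl}-6-methoxy-2-methylbenzoate | COC(=O)c1c(C)c(Cc2c(COC)cc(OCc3ccccc3)cc2OC)c(OCc2ccccc2)cc1OC | intermediate
15 | N-methoxy-N-methylacetamide | CC(=O)N(C)OC | starting material
16 | methyl 4-(benzyloxy)-3-{[4-(benzyloxy)-2-methoxy-6-(methoxymethyl)phenyl]methyl}-2-(lithiomethyl)-6-methoxybenzoate (lithium dienolate, drawn C-lithiated) | COC(=O)c1c(C[Li])c(Cc2c(COC)cc(OCc3ccccc3)cc2OC)c(OCc2ccccc2)cc1OC | intermediate (not isolated)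
17 | lithium alkoxide of the N-methoxy-N-methyl hemiaminal from 16 and 15 (racemic) | COC(=O)c1c(CC(C)(O[Li])N(C)OC)c(Cc2c(COC)cc(OCc3ccccc3)cc2OC)c(OCc2ccccc2)cc1OC | intermediate (not isolated)
18 | methyl 4-(benzyloxy)-3-{[4-(benzyloxy)-2-methoxy-6-(methoxymethyl)phenyl]methyl}-6-methoxy-2-(2-oxopropyl)benzoate | COC(=O)c1c(CC(C)=O)c(Cc2c(COC)cc(OCc3ccccc3)cc2OC)c(OCc2ccccc2)cc1OC | intermediate
19 | 6-(benzyloxy)-5-{[4-(benzyloxy)-2-methoxy-6-(methoxymethyl)phenyl]methyl}-8-methoxy-3-methyl-1H-isochromen-1-one | COCc1cc(OCc2ccccc2)cc(OC)c1Cc1c(OCc2ccccc2)cc(OC)c2c(=O)oc(C)cc12 | intermediate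
20 | 6-hydroxy-5-{[4-hydroxy-2-methoxy-6-(methoxymethyl)phenyl]methyl}-8-methoxy-3-methyl-1H-isochromen-1-one | COCc1cc(O)cc(OC)c1Cc1c(O)cc(OC)c2c(=O)oc(C)cc12 | target

**Step count and risks**
Total step count: 12. Longest linear sequence: 9 steps (5 → 6 → 8 → 9 → 10 → 12 → 14 → 18 → 19 → 20; steps 4 to 12).

The three steps most likely to fail:

Step 8 (exchange and addition between two doubly ortho-substituted partners). The exchange may be slow, or the hindered Grignard may add poorly. The fallback sets out from 10, uses 4 as partner, and comes back at 14, which also bypasses 12 and step 9. Reduce 10 with NaBH4 (MeOH, 0 °C) to [4-(benzyloxy)-2-methoxy-6-(methoxymethyl)phenyl]methanol F1. Convert it with SOCl2 (Et2O, 0 °C, used crude at once) into 5-(benzyloxy)-2-(chloromethyl)-1-methoxy-3-(methoxymethyl)benzene F2. Insert Zn dust in the presence of LiCl (THF, 0 °C to rt) to give {[4-(benzyloxy)-2-methoxy-6-(methoxymethyl)phenyl]methyl}zinc chloride F3. Cross-couple F3 with iodide 4 using Pd(OAc)2 and SPhos (2-dicyclohexylphosphino-2',6'-dimethoxybiphenyl), which give zerovalent palladium in the flask (THF, rt to 50 °C, Negishi coupling), to form 14 directly.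

Step 10 (lateral deprotonation and acylation of a crowded toluate). Conversion may be incomplete, or the anion may be quenched by the enolisable amide. The fallback sets out from 14 and comes back at 19, bypassing 18 and step 11. Saponify 14 (KOH, DMSO/H2O, 90 °C) to 4-(benzyloxy)-3-{[4-(benzyloxy)-2-methoxy-6-(methoxymethyl)phenyl]methyl}-6-methoxy-2-methylbenzoic acid F4. Treat F4 with LiN(i-Pr)2 (2.5 equiv, THF, −78 °C to 0 °C) to give the dilithio carboxylate dianion F5, which cannot self-condense. Acylate F5 with 15 at −78 °C to give 4-(benzyloxy)-3-{[4-(benzyloxy)-2-methoxy-6-(methoxymethyl)phenyl]methyl}-6-methoxy-2-(2-oxopropyl)benzoic acid F6. Cyclodehydrate F6 with Ac2O (80 °C) to 19.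

Step 12 (chemoselective hydrogenolysis). The lactone C3=C4 bond may be reduced, or the benzylic methyl ether may be lost. The fallback sets out from 18 and comes back at 20. Hydrogenolyse the benzyl ethers at the keto ester stage (H2, Pd/C, EtOAc, rt), where no enol-lactone double bond is present, to give methyl 4-hydroxy-3-{[4-hydroxy-2-methoxy-6-(methoxymethyl)phenyl]methyl}-6-methoxy-2-(2-oxopropyl)benzoate F7. Then close ring C with p-TsOH·H2O in toluene at 100 °C to give 20.

**Further compounds**
F1 | step 8 | [4-(benzyloxy)-2-methoxy-6-(methoxymethyl)phenyl]methanol | COCc1cc(OCc2ccccc2)cc(OC)c1CO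
F2 | step 8 | 5-(benzyloxy)-2-(chloromethyl)-1-methoxy-3-(methoxymethyl)benzene | COCc1cc(OCc2ccccc2)cc(OC)c1CCl
F3 | step 8 | {[4-(benzyloxy)-2-methoxy-6-(methoxymethyl)phenyl]methyl}zinc chloride | COCc1cc(OCc2ccccc2)cc(OC)c1C[Zn]Cl
F4 | step 10 | 4-(benzyloxy)-3-{[4-(benzyloxy)-2-methoxy-6-(methoxymethyl)phenyl]methyl}-6-methoxy-2-methylbenzoic acid | OC(=O)c1c(C)c(Cc2c(COC)cc(OCc3ccccc3)cc2OC)c(OCc2ccccc2)cc1OC
F5 | step 10 | lithium 4-(benzyloxy)-3-{[4-(benzyloxy)-2-methoxy-6-(methoxymethyl)phenyl]methyl}-2-(lithiomethyl)-6-methoxybenzoate | [Li]OC(=O)c1c(C[Li])c(Cc2c(COC)cc(OCc3ccccc3)cc2OC)c(OCc2ccccc2)cc1OC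
F6 | step 10 | 4-(benzyloxy)-3-{[4-(benzyloxy)-2-methoxy-6-(methoxymethyl)phenyl]methyl}-6-methoxy-2-(2-oxopropyl)benzoic acid | OC(=O)c1c(CC(C)=O)c(Cc2c(COC)cc(OCc3ccccc3)cc2OC)c(OCc2ccccc2)cc1OC
F7 | step 12 | methyl 4-hydroxy-3-{[4-hydroxy-2-methoxy-6-(methoxymethyl)phenyl]methyl}-6-methoxy-2-(2-oxopropyl)benzoate | COC(=O)c1c(CC(C)=O)c(Cc2c(COC)cc(O)cc2OC)c(O)cc1OC
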